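**Plan** (germacrane locants: ring carbons C1–C10; C11–C13 = α-methylene lactone carbons, lactone O on C8; C14 = CH2OH carbon on C10; C15 = butenolide carbonyl on C4, its O on C6; isobutyrate on C3)
1. Cuts: C5–C6 together with O6–C15 (ring closure), C3–C4 (iodo-aldol with methyl propiolate), C7–C8 (syn-aldol of a succinate imide with a C8–C3 enal), C10–C1 (B-alkyl Suzuki coupling); C13 is carried as CH2SPh.
2. Forward: the trans 12,8-lactone (ring A) is made first, the chain is grown to the C3 aldehyde and capped with a Z β-iodoenoate, then one chromium-mediated step closes the ten-membered ring B at C5–C6 and the butenolide ring C.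
3. Enabling feature: in seco-aldehyde 25 the C5–I bond is cis to the C15 ester across C4=C5, and the C6 aldehyde sits on C7 of ring A, whose trans C8 substituent runs into the ring-cis C9=C10 alkene; this fold brings C5 to C6 and places the new C6 alkoxide next to C15.
4. Stereochemistry: C7/C8 from the (S)-benzyl oxazolidinone; C3 from a chiral oxazaborolidinium catalyst; C6 from Felkin–Anh addition inside the macrocyclic transition state; C9=C10 from directed trans-hydroalumination/iodination and coupling with retention; C4=C5 from the Z iodoenoate.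
5. The C11 methylene is released by sulfoxide elimination and the C14 silyl ether is removed last.

Key step: step 16

Remark (assumption): the oxazaborolidinium catalyst of step 12 is assumed to shield one aldehyde face in the usual way, so that the (R)-diphenylprolinol-derived catalyst gives the 3S carbinol; if the sense proves opposite, the enantiomeric catalyst is used.

Abbreviations: TBDPS = tert-butyldiphenylsilyl, TBS = tert-butyldimethylsilyl, PMB = 4-methoxybenzyl.

**Step 1**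
Reactants: 1 but-2-yne-1,4-diol
Product: 2 4-(TBDPS-oxy)but-2-yn-1-ol
Conditions: NaH (1 equiv), THF, 0 °C to rt; then TBDPSCl (1 equiv)
Reagents that add atoms: tert-butyl(chloro)diphenylsilane, CC(C)(C)[Si](Cl)(c1ccccc1)c1ccccc1
Why: Mono-O-silylation of the symmetrical diol through its mono-sodium alkoxide leaves one propargylic hydroxyl free to direct the next step.

**Step 2**
Reactants: 2 4-(TBDPS-oxy)but-2-yn-1-ol
Product: 3 (Z)-4-(TBDPS-oxy)-3-iodobut-2-en-1-ol
Conditions: NaAlH2(OCH2CH2OMe)2, THF, 0 °C; then I2, −78 to 0 °C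
Reagents that add atoms: iodine, II
Why: The free alkoxide directs a trans-hydroalumination that puts hydride on C9 and aluminium on C10, and iodinolysis with retention gives the Z iodide that fixes the ring-cis C9=C10 geometry.

**Step 3**
Reactants: 3 (Z)-4-(TBDPS-oxy)-3-iodobut-2-en-1-ol, 4 allyl 4-methoxybenzyl ether
Product: 6 (E)-3-[(TBDPS-oxy)methyl]-6-(PMB-oxy)hex-2-en-1-ol, via alkylborane 5 (not isolated)
Conditions: 4, 9-BBN, THF, rt; then 3, Pd(dppf)Cl2, AsPh3, Cs2CO3, DMF/H2O, rt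
Reagents that add atoms: 9-borabicyclo[3.3.1]nonane, B1C2CCCC1CCC2 (boron stays only in intermediate 5)
Why: Anti-Markovnikov hydroboration and B-alkyl Suzuki–Miyaura coupling with retention at the alkenyl iodide form the C10–C1 bond and place the new chain cis to the CH2OH group.

**Step 4**
Reactants: 6 (E)-3-[(TBDPS-oxy)methyl]-6-(PMB-oxy)hex-2-en-1-ol
Product: 7 (E)-3-[(TBDPS-oxy)methyl]-6-(PMB-oxy)hex-2-enal
Conditions: MnO2, CH2Cl2, rt
Reagents that add atoms: none
Why: Neutral allylic oxidation with MnO2 should give the enal without isomerising the trisubstituted alkene.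

**Step 5**
Reactants: 8 (S)-4-benzyloxazolidin-2-one, 9 methyl 4-chloro-4-oxobutanoate
Product: 10 methyl 4-[(S)-4-benzyl-2-oxooxazolidin-3-yl]-4-oxobutanoate
Conditions: n-BuLi, THF, −78 °C; then 9, −78 to 0 °C
Reagents that add atoms: none
Why: N-Acylation of the lithiated oxazolidinone by the acid chloride gives the succinate half-imide for auxiliary-controlled enolisation.

**Step 6**
Reactants: 7 (E)-3-[(TBDPS-oxy)methyl]-6-(PMB-oxy)hex-2-enal, 10 methyl 4-[(S)-4-benzyl-2-oxooxazolidin-3-yl]-4-oxobutanoate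
Product: 12 (S)-4-benzyl-3-[(2R,3S)-2-{(E)-2-[(TBDPS-oxy)methyl]-5-(PMB-oxy)pent-1-en-1-yl}-5-oxotetrahydrofuran-3-carbonyl]oxazolidin-2-one, via syn-aldol adduct 11 (not isolated)
Conditions: 10, Bu2BOTf, iPr2NEt, CH2Cl2, 0 °C; 7, −78 to 0 °C; pH 7 buffer, MeOH, H2O2; then PPTS (cat.), CH2Cl2, rt
Reagents that add atoms: none
Why: In this Evans syn-aldol the Z boron enolate, formed only next to the imide carbonyl, adds to the enal through a chair Zimmerman–Traxler transition state on the face away from the benzyl group to set C7 and C8, and closure of the C8 hydroxyl on the methyl ester turns the syn aldol into the 7,8-trans γ-lactone.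

**Step 7**
Reactants: 12 trans-lactone imide
Product: 13 (4R,5R)-5-{(E)-2-[(TBDPS-oxy)methyl]-5-(PMB-oxy)pent-1-en-1-yl}-4-(hydroxymethyl)dihydrofuran-2(3H)-one
Conditions: NaBH4, THF/H2O, 0 °C; NH4Cl quench
Reagents that add atoms: none
Why: Borohydride reduces the activated exocyclic imide carbonyl much faster than the γ-lactone, releasing the auxiliary and the C6 primary alcohol without touching C7.

**Step 8**
Reactants: 13 hydroxymethyl lactone
Product: 14 (4R,5R)-4-[(TBS-oxy)methyl]-5-{(E)-2-[(TBDPS-oxy)methyl]-5-(PMB-oxy)pent-1-en-1-yl}dihydrofuran-2(3H)-one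
Conditions: TBSCl, imidazole, DMF, 0 °C to rt
Reagents that add atoms: tert-butyl(chloro)dimethylsilane, CC(C)(C)[Si](C)(C)Cl
Why: Imidazole-promoted silylation protects the C6 alcohol as a TBS ether that can later be removed in the presence of the TBDPS ether.

**Step 9**
Reactants: 14 TBS-protected lactone
Product: 16 (3S,4R,5R)-4-[(TBS-oxy)methyl]-5-{(E)-2-[(TBDPS-oxy)methyl]-5-(PMB-oxy)pent-1-en-1-yl}-3-[(phenylsulfanyl)methyl]dihydrofuran-2(3H)-one, via silyl ketene acetal 15 (not isolated)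
Conditions: LiN(iPr)2, THF, −78 °C; Me3SiCl; then PhSCH2Cl, ZnBr2 (cat.), CH2Cl2, rt
Reagents that add atoms: chloromethyl phenyl sulfide, ClCSc1ccccc1; chlorotrimethylsilane, C[Si](C)(C)Cl (silicon stays only in intermediate 15)
Why: The lactone enolate is trapped as its silyl ketene acetal and alkylated at C11 by the thionium ion from PhSCH2Cl and ZnBr2 (Mukaiyama-type alkylation) anti to the C7 substituent, which installs C13 as a sulfide-masked methylene that tolerates the later iodide, Lewis acid and aldehyde stages.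

**Step 10**
Reactants: 16 phenylsulfanylmethyl lactone
Product: 17 (3S,4R,5R)-4-[(TBS-oxy)methyl]-5-{(E)-2-[(TBDPS-oxy)methyl]-5-hydroxypent-1-en-1-yl}-3-[(phenylsulfanyl)methyl]dihydrofuran-2(3H)-one
Conditions: DDQ, CH2Cl2/pH 7 buffer, 0 °C
Reagents that add atoms: none
Why: DDQ oxidises only the electron-rich PMB ether (through its benzylic oxocarbenium ion) and should leave the silyl ethers and the aryl sulfide intact under buffered conditions.

**Step 11**
Reactants: 17 C3 alcohol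
Product: 18 (3S,4R,5R)-4-[(TBS-oxy)methyl]-5-{(E)-2-[(TBDPS-oxy)methyl]-5-oxopent-1-en-1-yl}-3-[(phenylsulfanyl)methyl]dihydrofuran-2(3H)-one
Conditions: Dess–Martin periodinane, NaHCO3, CH2Cl2, rt
Reagents that add atoms: none
Why: Dess–Martin oxidation converts the primary alcohol to the aldehyde under buffered conditions that do not oxidise the sulfide.

**Step 12**
Reactants: 18 C3 aldehyde, 19 methyl propiolate
Product: 22 methyl (2Z,3S,6E)-6-[(TBDPS-oxy)methyl]-3-hydroxy-2-(iodomethylidene)-7-{(2R,3R,4S)-3-[(TBS-oxy)methyl]-5-oxo-4-[(phenylsulfanyl)methyl]tetrahydrofuran-2-yl}hept-6-enoate, via silyl iodoallenolate 20 (not isolated), via trimethylsilyl ether 21 (not isolated)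
Conditions: 19, Me3SiI, triflimide salt of N-protonated (R)-B-(o-tolyl)-diphenylprolinol oxazaborolidine (20 mol %), CH2Cl2, −78 °C; then 1 M HCl, THF, 0 °C
Reagents that add atoms: iodotrimethylsilane, C[Si](C)(C)I (iodine stays in 22; the silyl group only in 20 and 21)
Why: In this catalytic asymmetric iodo-aldol (β-iodo Morita–Baylis–Hillman) reaction, iodide from Me3SiI adds to the propiolate to give the silyl iodoallenolate, whose α-carbon attacks the aldehyde bound to the chiral boron cation, giving the Z iodoenoate (iodine cis to the ester) and the 3S carbinol under catalyst control far from the existing stereocenters.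

**Step 13**
Reactants: 22 β-iodo hydroxy enoate
Product: 23 methyl (2Z,3S,6E)-6-[(TBDPS-oxy)methyl]-2-(iodomethylidene)-3-(isobutyryloxy)-7-{(2R,3R,4S)-3-[(TBS-oxy)methyl]-5-oxo-4-[(phenylsulfanyl)methyl]tetrahydrofuran-2-yl}hept-6-enoate
Conditions: iPrCOCl, pyridine, CH2Cl2, 0 °C
Reagents that add atoms: isobutyryl chloride, CC(C)C(Cl)=O
Why: Acylation of the secondary allylic alcohol with the acid chloride installs the isobutyrate of the target, and no strongly nucleophilic amine catalyst is used so that the β-iodoenoate is not attacked.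

**Step 14**
Reactants: 23 isobutyrate
Product: 24 methyl (2Z,3S,6E)-6-[(TBDPS-oxy)methyl]-7-{(2R,3R,4S)-3-(hydroxymethyl)-5-oxo-4-[(phenylsulfanyl)methyl]tetrahydrofuran-2-yl}-2-(iodomethylidene)-3-(isobutyryloxy)hept-6-enoate
Conditions: HF·pyridine, pyridine, THF, 0 °C
Reagents that add atoms: none
Why: Buffered fluoride cleaves the primary TBS ether much faster than the bulkier TBDPS ether and leaves the esters and the vinyl iodide untouched.

**Step 15**
Reactants: 24 C6 alcohol
Product: 25 methyl (2Z,3S,6E)-6-[(TBDPS-oxy)methyl]-7-{(2R,3S,4S)-3-formyl-5-oxo-4-[(phenylsulfanyl)methyl]tetrahydrofuran-2-yl}-2-(iodomethylidene)-3-(isobutyryloxy)hept-6-enoate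
Conditions: Dess–Martin periodinane, NaHCO3, CH2Cl2, 0 °C to rt; crude aldehyde used at once
Reagents that add atoms: none
Why: Bicarbonate-buffered Dess–Martin oxidation gives the C6 aldehyde without a base strong enough to epimerise C7 or eliminate the C8 lactone oxygen.

**Step 16**
Reactants: 25 seco iodoenoate aldehyde
Product: 27 (3S,6R,7S,8R,11S)-14-(TBDPS-oxy)-3-(isobutyryloxy)-13-(phenylsulfanyl)-11,13-dihydrogermacra-4,9-diene-12,8:15,6-diolide, via ring-closed hydroxy ester 26 (not isolated)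
Conditions: CrCl2 (10 equiv), NiCl2 (0.1 equiv), degassed DMSO, rt, 2 mM, slow addition of 25
Reagents that add atoms: none
Why: Zerovalent nickel, formed from NiCl2 by CrCl2, inserts into the C5–I bond and passes the alkenyl group to trivalent chromium with retention of the C4=C5 geometry, the alkenylchromium adds to the C6 aldehyde, and the chromium alkoxide, which lies cis to the C15 methyl ester, expels methoxide to give the butenolide. The closest known reaction types are the Nozaki–Hiyama–Kishi macrocyclisation of iodoalkenyl aldehydes to nine- and ten-membered rings and the chromium-mediated addition of (Z)-β-iodoacrylates to aldehydes that ends in lactonisation. Ring B (C1–C10) closes by exo-trig addition of C5 to the C6 carbonyl, with C4=C5 becoming the ring-trans alkene because C3 and iodine are trans in 25, and ring C (C4, C5, C6, O, C15) closes by 5-exo-trig acyl substitution. The new C6 center is set by substrate control: the tether through C8 allows only approaches in which C5 is gauche to C8, and of these the Felkin–Anh one (C5 anti to the C7–C11 bond, passing H7, carbonyl oxygen on the C8 side) leads to 6R. The step needs ring closure to win over oligomerisation, which the trans-lactone ring A and the ring-cis C9=C10 alkene favour by folding the chain and which high dilution with slow addition secures, and it needs chemoselectivity for the aldehyde, which alkenylchromium reagents show over lactones, esters and sulfides. C7 should keep its configuration because the medium is not basic.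

**Step 17**
Reactants: 27 macrocyclic sulfide
Product: 29 (3S,6R,7S,8R)-14-(TBDPS-oxy)-3-(isobutyryloxy)germacra-4,9,11(13)-triene-12,8:15,6-diolide, via sulfoxide 28 (not isolated)
Conditions: mCPBA (1.0 equiv), CH2Cl2, −78 °C; then PhMe, 100 °C
Reagents that add atoms: 3-chloroperbenzoic acid, OOC(=O)c1cccc(Cl)c1 (oxygen stays only in intermediate 28)
Why: Selective S-oxidation at low temperature and thermal syn-elimination of benzenesulfenic acid from the sulfoxide, whose only β-hydrogen is H11, release the exocyclic C11=C13 methylene regiospecifically (sulfoxide elimination).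

**Step 18**
Reactants: 29 TBDPS ether of the target
Product: 30 (3S,6R,7S,8R)-14-hydroxy-3-(isobutyryloxy)germacra-4,9,11(13)-triene-12,8:15,6-diolide (target)
Conditions: HF·pyridine, pyridine, THF, 0 °C to rt
Reagents that add atoms: none
Why: Buffered HF removes the primary allylic TBDPS group without the conjugate additions to the two unsaturated lactones that a basic fluoride source could cause.

**Compound list**
1 | but-2-yne-1,4-diol | OCC#CCO | starting material
2 | 4-(TBDPS-oxy)but-2-yn-1-ol | OCC#CCO[Si](c1ccccc1)(c1ccccc1)C(C)(C)C | intermediate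
3 | (Z)-4-(TBDPS-oxy)-3-iodobut-2-en-1-ol | OC/C=C(I)/CO[Si](c1ccccc1)(c1ccccc1)C(C)(C)C | intermediate
4 | 1-[(allyloxy)methyl]-4-methoxybenzene (allyl 4-methoxybenzyl ether) | C=CCOCc1ccc(OC)cc1 | starting material
5 | 9-[3-(PMB-oxy)propyl]-9-borabicyclo[3.3.1]nonane (formed in the flask) | COc1ccc(COCCCB2C3CCCC2CCC3)cc1 | intermediate
6 | (E)-3-[(TBDPS-oxy)methyl]-6-(PMB-oxy)hex-2-en-1-ol (CH2OH cis to the PMB-oxypropyl chain) | OC/C=C(/CO[Si](c1ccccc1)(c1ccccc1)C(C)(C)C)CCCOCc1ccc(OC)cc1 | intermediate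
7 | (E)-3-[(TBDPS-oxy)methyl]-6-(PMB-oxy)hex-2-enal | O=C/C=C(/CO[Si](c1ccccc1)(c1ccccc1)C(C)(C)C)CCCOCc1ccc(OC)cc1 | intermediate
8 | (S)-4-benzyloxazolidin-2-one | O=C1N[C@@H](Cc2ccccc2)CO1 | starting material
9 | methyl 4-chloro-4-oxobutanoate | COC(=O)CCC(Cl)=O | starting material
10 | methyl 4-[(S)-4-benzyl-2-oxooxazolidin-3-yl]-4-oxobutanoate | COC(=O)CCC(=O)N1[C@@H](Cc2ccccc2)COC1=O | intermediate
11 | methyl (3S,4R,5E)-3-[(S)-4-benzyl-2-oxooxazolidine-3-carbonyl]-6-[(TBDPS-oxy)methyl]-4-hydroxy-9-(PMB-oxy)non-5-enoate (syn-aldol adduct, formed in the flask) | COC(=O)C[C@@H]([C@H](O)/C=C(/CO[Si](c1ccccc1)(c1ccccc1)C(C)(C)C)CCCOCc1ccc(OC)cc1)C(=O)N1[C@@H](Cc2ccccc2)COC1=O | intermediate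
12 | (S)-4-benzyl-3-[(2R,3S)-2-{(E)-2-[(TBDPS-oxy)methyl]-5-(PMB-oxy)pent-1-en-1-yl}-5-oxotetrahydrofuran-3-carbonyl]oxazolidin-2-one (trans-lactone) | O=C1O[C@H](/C=C(/CO[Si](c2ccccc2)(c2ccccc2)C(C)(C)C)CCCOCc2ccc(OC)cc2)[C@@H](C(=O)N2[C@@H](Cc3ccccc3)COC2=O)C1 | intermediate
13 | (4R,5R)-5-{(E)-2-[(TBDPS-oxy)methyl]-5-(PMB-oxy)pent-1-en-1-yl}-4-(hydroxymethyl)dihydrofuran-2(3H)-one | O=C1O[C@H](/C=C(/CO[Si](c2ccccc2)(c2ccccc2)C(C)(C)C)CCCOCc2ccc(OC)cc2)[C@@H](CO)C1 | intermediate
14 | (4R,5R)-4-[(TBS-oxy)methyl]-5-{(E)-2-[(TBDPS-oxy)methyl]-5-(PMB-oxy)pent-1-en-1-yl}dihydrofuran-2(3H)-one | O=C1O[C@H](/C=C(/CO[Si](c2ccccc2)(c2ccccc2)C(C)(C)C)CCCOCc2ccc(OC)cc2)[C@@H](CO[Si](C)(C)C(C)(C)C)C1 | intermediate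
15 | 2-(trimethylsilyloxy)-4,5-dihydrofuran derived from 14, same C7 and C8 configuration (silyl ketene acetal, formed in the flask) | C[Si](C)(C)OC1=C[C@H](CO[Si](C)(C)C(C)(C)C)[C@@H](/C=C(/CO[Si](c2ccccc2)(c2ccccc2)C(C)(C)C)CCCOCc2ccc(OC)cc2)O1 | intermediate
16 | (3S,4R,5R)-4-[(TBS-oxy)methyl]-5-{(E)-2-[(TBDPS-oxy)methyl]-5-(PMB-oxy)pent-1-en-1-yl}-3-[(phenylsulfanyl)methyl]dihydrofuran-2(3H)-one (all-trans) | O=C1O[C@H](/C=C(/CO[Si](c2ccccc2)(c2ccccc2)C(C)(C)C)CCCOCc2ccc(OC)cc2)[C@@H](CO[Si](C)(C)C(C)(C)C)[C@@H]1CSc1ccccc1 | intermediate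
17 | (3S,4R,5R)-4-[(TBS-oxy)methyl]-5-{(E)-2-[(TBDPS-oxy)methyl]-5-hydroxypent-1-en-1-yl}-3-[(phenylsulfanyl)methyl]dihydrofuran-2(3H)-one | O=C1O[C@H](/C=C(/CO[Si](c2ccccc2)(c2ccccc2)C(C)(C)C)CCCO)[C@@H](CO[Si](C)(C)C(C)(C)C)[C@@H]1CSc1ccccc1 | intermediate
18 | (3S,4R,5R)-4-[(TBS-oxy)methyl]-5-{(E)-2-[(TBDPS-oxy)methyl]-5-oxopent-1-en-1-yl}-3-[(phenylsulfanyl)methyl]dihydrofuran-2(3H)-one | O=C1O[C@H](/C=C(/CO[Si](c2ccccc2)(c2ccccc2)C(C)(C)C)CCC=O)[C@@H](CO[Si](C)(C)C(C)(C)C)[C@@H]1CSc1ccccc1 | intermediate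
19 | methyl propiolate | C#CC(=O)OC | starting material
20 | (3-iodo-1-methoxypropa-1,2-dien-1-yl)oxy-trimethylsilane (silyl iodoallenolate, formed in the flask) | COC(O[Si](C)(C)C)=C=CI | intermediate
21 | 3-O-trimethylsilyl ether of 22 (formed in the flask) | O=C1O[C@H](/C=C(/CO[Si](c2ccccc2)(c2ccccc2)C(C)(C)C)CC[C@H](O[Si](C)(C)C)/C(=C/I)C(=O)OC)[C@@H](CO[Si](C)(C)C(C)(C)C)[C@@H]1CSc1ccccc1 | intermediate
22 | methyl (2Z,3S,6E)-6-[(TBDPS-oxy)methyl]-3-hydroxy-2-(iodomethylidene)-7-{(2R,3R,4S)-3-[(TBS-oxy)methyl]-5-oxo-4-[(phenylsulfanyl)methyl]tetrahydrofuran-2-yl}hept-6-enoate | O=C1O[C@H](/C=C(/CO[Si](c2ccccc2)(c2ccccc2)C(C)(C)C)CC[C@H](O)/C(=C/I)C(=O)OC)[C@@H](CO[Si](C)(C)C(C)(C)C)[C@@H]1CSc1ccccc1 | intermediate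
23 | 3-O-isobutyrate of 22 | O=C1O[C@H](/C=C(/CO[Si](c2ccccc2)(c2ccccc2)C(C)(C)C)CC[C@H](OC(=O)C(C)C)/C(=C/I)C(=O)OC)[C@@H](CO[Si](C)(C)C(C)(C)C)[C@@H]1CSc1ccccc1 | intermediate
24 | methyl (2Z,3S,6E)-6-[(TBDPS-oxy)methyl]-7-{(2R,3R,4S)-3-(hydroxymethyl)-5-oxo-4-[(phenylsulfanyl)methyl]tetrahydrofuran-2-yl}-2-(iodomethylidene)-3-(isobutyryloxy)hept-6-enoate | O=C1O[C@H](/C=C(/CO[Si](c2ccccc2)(c2ccccc2)C(C)(C)C)CC[C@H](OC(=O)C(C)C)/C(=C/I)C(=O)OC)[C@@H](CO)[C@@H]1CSc1ccccc1 | intermediate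
25 | methyl (2Z,3S,6E)-6-[(TBDPS-oxy)methyl]-7-{(2R,3S,4S)-3-formyl-5-oxo-4-[(phenylsulfanyl)methyl]tetrahydrofuran-2-yl}-2-(iodomethylidene)-3-(isobutyryloxy)hept-6-enoate | O=C1O[C@H](/C=C(/CO[Si](c2ccccc2)(c2ccccc2)C(C)(C)C)CC[C@H](OC(=O)C(C)C)/C(=C/I)C(=O)OC)[C@@H](C=O)[C@@H]1CSc1ccccc1 | intermediate
26 | ten-membered (6R)-6-hydroxy 15-methyl ester, present as its chromium alkoxide (ring-closed hydroxy ester, formed in the flask) | c1ccccc1SC[C@@H]1C(=O)O[C@@H]2/C=C(/CO[Si](c3ccccc3)(c3ccccc3)C(C)(C)C)CC[C@H](OC(=O)C(C)C)/C(C(=O)OC)=C/[C@@H](O)[C@@H]12 | intermediate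
27 | (3S,6R,7S,8R,11S)-14-(TBDPS-oxy)-3-(isobutyryloxy)-13-(phenylsulfanyl)-11,13-dihydrogermacra-4,9-diene-12,8:15,6-diolide | c1ccccc1SC[C@@H]1C(=O)O[C@@H]2/C=C(/CO[Si](c3ccccc3)(c3ccccc3)C(C)(C)C)CC[C@H](OC(=O)C(C)C)C3=C[C@@H](OC3=O)[C@@H]12 | intermediate
28 | S-oxide of 27, mixture at sulfur (formed in the flask) | O=S(c1ccccc1)C[C@@H]1C(=O)O[C@@H]2/C=C(/CO[Si](c3ccccc3)(c3ccccc3)C(C)(C)C)CC[C@H](OC(=O)C(C)C)C3=C[C@@H](OC3=O)[C@@H]12 | intermediate
29 | (3S,6R,7S,8R)-14-(TBDPS-oxy)-3-(isobutyryloxy)germacra-4,9,11(13)-triene-12,8:15,6-diolide | C=C1C(=O)O[C@@H]2/C=C(/CO[Si](c3ccccc3)(c3ccccc3)C(C)(C)C)CC[C@H](OC(=O)C(C)C)C3=C[C@@H](OC3=O)[C@@H]12 | intermediate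
30 | (3S,6R,7S,8R)-14-hydroxy-3-(isobutyryloxy)germacra-4,9,11(13)-triene-12,8:15,6-diolide (C4=C5 trans in the ring, C9=C10 cis in the ring) | C=C1C(=O)O[C@@H]2/C=C(/CO)CC[C@H](OC(=O)C(C)C)C3=C[C@@H](OC3=O)[C@@H]12 | target

**Step count and risks**
Total steps: 18. Longest linear sequence: 17 steps (steps 1–4 and 6–18; step 5 is a side branch).

Steps most likely to fail:

1. Step 16. Intermolecular coupling may compete with closure of the strained ten-membered ring, the alkenylchromium may be protonated before it reaches the aldehyde, or C5 may add to the other aldehyde face. Fallback: make the C5–C6 bond intermolecularly and close ring B at C3–C4 instead. The fallback sets out from 16. HF·pyridine removes the TBS group to give the C6 alcohol F1, and Dess–Martin oxidation gives the C6 aldehyde F2. CrCl2/NiCl2 coupling of F2 with methyl (Z)-3-iodoacrylate gives, after lactonisation in the flask, the open-chain butenolide F3, whose C6 epimers can be separated at this stage (Felkin–Anh control, or a chiral sulfonamide ligand on chromium). I2/pyridine iodinates C4 to give the 4-iodobutenolide F4. DDQ frees the C3 alcohol F5 and Dess–Martin oxidation gives the C3 aldehyde F6. An intramolecular CrCl2/NiCl2 addition of C4 to the C3 aldehyde closes the ten-membered ring as the macrocyclic 3-hydroxy compound F7, and isobutyryl chloride/pyridine brings the route back to 27. The C3 configuration would then rest on macrocyclic control.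

2. Step 12. The chiral boron cation may give poor facial control on this Lewis-basic aldehyde, and Me3SiI may start to cleave silyl ethers before the aldehyde is consumed. Fallback: set C3 by reduction instead of by C–C bond formation. From 18, MgI2-promoted iodo-aldol reaction with 19 (CH2Cl2, 0 °C, no chiral catalyst) gives the adduct as a mixture of C3 epimers F8. Dess–Martin oxidation gives the β-iodo alkylidene keto ester F9. Reduction with catecholborane and the (R)-methyl-CBS oxazaborolidine (Corey–Bakshi–Shibata reduction, alkenyl group as the large substituent) should give the 3S alcohol and rejoins the route at 22.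

3. Step 17. The peracid may over-oxidise the sulfide or attack the C9=C10 alkene, and the strained dilactone may not survive the heating needed for the elimination. Fallback: replace oxidation and thermolysis by alkylation and base-induced elimination. From 27, MeOTf with 2,6-di-tert-butylpyridine (CH2Cl2, 0 °C) gives the S-methyl sulfonium triflate F10, and iPr2NEt at 0 °C eliminates methyl phenyl sulfide by an E1cB path to give 29.

**Further compounds**
F1 | step 16 | (3S,4R,5R)-5-{(E)-2-[(TBDPS-oxy)methyl]-5-(PMB-oxy)pent-1-en-1-yl}-4-(hydroxymethyl)-3-[(phenylsulfanyl)methyl]dihydrofuran-2(3H)-one | O=C1O[C@H](/C=C(/CO[Si](c2ccccc2)(c2ccccc2)C(C)(C)C)CCCOCc2ccc(OC)cc2)[C@@H](CO)[C@@H]1CSc1ccccc1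
F2 | step 16 | 4-formyl analogue of F1 (C6 aldehyde) | O=C1O[C@H](/C=C(/CO[Si](c2ccccc2)(c2ccccc2)C(C)(C)C)CCCOCc2ccc(OC)cc2)[C@@H](C=O)[C@@H]1CSc1ccccc1
F3 | step 16 | open-chain (6R)-butenolide: lactone ring A carrying a 5-oxo-2,5-dihydrofuran-2-yl group on C7 | O=C1O[C@H](/C=C(/CO[Si](c2ccccc2)(c2ccccc2)C(C)(C)C)CCCOCc2ccc(OC)cc2)[C@@H]([C@H]2C=CC(=O)O2)[C@@H]1CSc1ccccc1
F4 | step 16 | 4-iodobutenolide from F3 | O=C1O[C@H](/C=C(/CO[Si](c2ccccc2)(c2ccccc2)C(C)(C)C)CCCOCc2ccc(OC)cc2)[C@@H]([C@H]2C=C(I)C(=O)O2)[C@@H]1CSc1ccccc1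
F5 | step 16 | C3 alcohol from F4 | O=C1O[C@H](/C=C(/CO[Si](c2ccccc2)(c2ccccc2)C(C)(C)C)CCCO)[C@@H]([C@H]2C=C(I)C(=O)O2)[C@@H]1CSc1ccccc1
F6 | step 16 | C3 aldehyde from F5 | O=C1O[C@H](/C=C(/CO[Si](c2ccccc2)(c2ccccc2)C(C)(C)C)CCC=O)[C@@H]([C@H]2C=C(I)C(=O)O2)[C@@H]1CSc1ccccc1
F7 | step 16 | (3S,6R,7S,8R,11S)-14-(TBDPS-oxy)-3-hydroxy-13-(phenylsulfanyl)-11,13-dihydrogermacra-4,9-diene-12,8:15,6-diolide | c1ccccc1SC[C@@H]1C(=O)O[C@@H]2/C=C(/CO[Si](c3ccccc3)(c3ccccc3)C(C)(C)C)CC[C@H](O)C3=C[C@@H](OC3=O)[C@@H]12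
F8 | step 12 | mixture of C3 epimers of 22 | O=C1O[C@H](/C=C(/CO[Si](c2ccccc2)(c2ccccc2)C(C)(C)C)CCC(O)/C(=C/I)C(=O)OC)[C@@H](CO[Si](C)(C)C(C)(C)C)[C@@H]1CSc1ccccc1
F9 | step 12 | 3-oxo analogue of 22 (Z β-iodo alkylidene keto ester) | O=C1O[C@H](/C=C(/CO[Si](c2ccccc2)(c2ccccc2)C(C)(C)C)CCC(=O)/C(=C/I)C(=O)OC)[C@@H](CO[Si](C)(C)C(C)(C)C)[C@@H]1CSc1ccccc1
F10 | step 17 | S-methyl sulfonium triflate of 27 (mixture at sulfur) | C[S+](c1ccccc1)C[C@@H]1C(=O)O[C@@H]2/C=C(/CO[Si](c3ccccc3)(c3ccccc3)C(C)(C)C)CC[C@H](OC(=O)C(C)C)C3=C[C@@H](OC3=O)[C@@H]12.[O-]S(=O)(=O)C(F)(F)F
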